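**Plan**

1. Numbering used throughout: C1 = ring-fusion CH, C2 = CH2, C3 = CH(OAc), C4 = C(Me)–O, C5–C14 = the ten-carbon bridge (C7 carbinol, C8 exo-methylene, C11=C12 E-alkene), C15 = CMe2.
2. Enabling feature: the oxane ring O–C15–C1–C2–C3–C4 holds a vinyl acetate unit (C2–C3–OAc) between C1, a carbon β to the ring oxygen that can be a radical, and C4, the fully substituted ether carbon that can be the β-carbon of a β-alkoxyacrylate. C1 and C4 are also members of the 14-membered carbocycle.
3. Retrosynthesis: cut C1–C2 and C3–C4 (radical annulation with vinyl acetate; the C4 methyl is traced back to CH2CO2R). Then cut C7–C8 (Ni/Cr macrocyclization), then the C4–O enol ether bond (oxa-Michael addition). This leaves geranylacetone (C8–C15 with the methylene and methyl carbons) and a six-carbon ynoate (C4–C7 and the later C4 methyl).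
4. Forward order of rings: open-chain ether, then the 14-membered oxacycle (C7–C8 closure), then oxane ring and 14-membered carbocycle together in one transannular step, then decarboxylation of CH2CO2H to the C4 methyl.
5. Stereochemistry: C7 comes from the chiral ligand in the Ni/Cr step. C1, C3 and C4 arise in the key step: C1 by attack anti to the C7 silyloxy group, C4 by the bridged topology, C3 by exo placement of the acetoxy group. The E-alkene comes from geranylacetone.

Key step: step 10

Remark: the selenium-bearing carbon (C1) is carried as a mixture of epimers from step 3 to step 9; this is of no consequence because C1 becomes a planar radical in step 10.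

**Step 1**
Reactants: 1 geranylacetone; 2 N-phenylbis(trifluoromethanesulfonimide)
Product: 3 (E)-6,10-dimethylundeca-1,5,9-trien-2-yl trifluoromethanesulfonate
Conditions: LiN(i-Pr)2, THF, −78 °C; then 2, −78 → 0 °C
Reagents that add atoms: 2 N-phenylbis(trifluoromethanesulfonimide), O=S(=O)(N(c1ccccc1)S(=O)(=O)C(F)(F)F)C(F)(F)F
Why: Kinetic deprotonation of the methyl ketone on the methyl side and O-sulfonylation of the terminal lithium enolate (enol triflate formation) should give the 1,1-disubstituted alkenyl triflate that later serves as the alkenyl donor.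

**Step 2**
Reactants: 3 enol triflate; 4 N-bromosuccinimide; 5 water
Product: 6 (E)-9-bromo-10-hydroxy-6,10-dimethylundeca-1,5-dien-2-yl trifluoromethanesulfonate (racemic bromohydrin)
Conditions: N-bromosuccinimide (1.05 equiv), THF/H2O (2:1), 0 °C
Reagents that add atoms: 4 N-bromosuccinimide, O=C1CCC(=O)N1Br; 5 water, O
Why: Bromohydrin formation: the bromonium ion should form at the terminal trisubstituted alkene (the most electron-rich and accessible one; the enol triflate alkene is deactivated) and water opens it at the tertiary carbon, so the tertiary alcohol on C15 and a leaving group on C1 arise together; the new stereocenter is racemic and is erased in step 10.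

**Step 3**
Reactants: 6 bromohydrin; 7 diphenyl diselenide
Product: 9 (E)-10-hydroxy-6,10-dimethyl-9-(phenylselanyl)undeca-1,5-dien-2-yl trifluoromethanesulfonate (racemic), via epoxide 8 (not isolated)
Conditions: (PhSe)2 (0.55 equiv), NaBH4, EtOH, 0 → 50 °C
Reagents that add atoms: 7 diphenyl diselenide, c1ccc(cc1)[Se][Se]c1ccccc1
Why: The basic ethanolic selenolate should close the bromohydrin to the epoxide, which phenylselenolate opens by SN2 attack at the less hindered secondary carbon C1 (direct displacement of bromide would give the same compound); this places the radical precursor next to the free tertiary alcohol.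

**Step 4**
Reactants: 10 3-bromo-1,1-dimethoxypropane; 11 lithium acetylide–ethylenediamine complex
Product: 12 5,5-dimethoxypent-1-yne
Conditions: DMSO, 10 → 25 °C
Reagents that add atoms: 11 lithium acetylide–ethylenediamine complex, [Li+].[C-]#C.NCCN
Why: SN2 alkylation of the acetylide by the primary bromide, a standard route to terminal alkynes.

**Step 5**
Reactants: 12 5,5-dimethoxypent-1-yne; 13 2-(trimethylsilyl)ethyl chloroformate
Product: 14 2-(trimethylsilyl)ethyl 6,6-dimethoxyhex-2-ynoate
Conditions: n-BuLi, THF, −78 °C; then 13, −78 → 0 °C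
Reagents that add atoms: 13 2-(trimethylsilyl)ethyl chloroformate, C[Si](C)(C)CCOC(=O)Cl
Why: Deprotonation of the terminal alkyne and acylation of the lithium acetylide by the chloroformate should give the ynoate.

**Step 6**
Reactants: 9 hydroxy selenide; 14 ynoate
Product: 15 2-(trimethylsilyl)ethyl (E)-3-{[(E)-2,6-dimethyl-3-(phenylselanyl)-10-(trifluoromethanesulfonyloxy)undeca-6,10-dien-2-yl]oxy}-6,6-dimethoxyhex-2-enoate
Conditions: NaH (0.2 equiv), THF, 0 → 25 °C
Reagents that add atoms: none
Why: Oxa-Michael (conjugate) addition of the tertiary alkoxide to the ynoate, with the alkoxide regenerated by proton transfer, should give the thermodynamically preferred E β-alkoxy enoate and so joins the C15 oxygen to C4; the catalytic amount of base is chosen to spare the enol triflate.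

**Step 7**
Reactants: 15 acetal; 5 water
Product: 16 2-(trimethylsilyl)ethyl (E)-3-{[(E)-2,6-dimethyl-3-(phenylselanyl)-10-(trifluoromethanesulfonyloxy)undeca-6,10-dien-2-yl]oxy}-6-oxohex-2-enoate
Conditions: pyridinium p-toluenesulfonate (cat.), acetone/H2O (10:1), 45 °C
Reagents that add atoms: 5 water, O
Why: Acid-catalysed hydrolysis of the dimethyl acetal; the β-alkoxy enoate is a vinylogous carbonate and far less acid-labile than a simple enol ether.

**Step 8**
Reactants: 16 aldehyde enol triflate
Product: 17 2-(trimethylsilyl)ethyl (E)-2-[(5R,9E)-5-hydroxy-10,14,14-trimethyl-6-methylidene-13-(phenylselanyl)oxacyclotetradec-9-en-2-ylidene]acetate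
Conditions: CrCl2 (6 equiv), NiCl2 (0.05 equiv), chiral 2-(4-isopropyl-4,5-dihydrooxazol-2-yl)aryl methanesulfonamide ligand (6.6 equiv, the enantiomer that delivers the R carbinol), Et3N (6.6 equiv), THF, 25 °C, slow addition of 16 to a final 2 mM
Reagents that add atoms: none
Why: Nozaki–Hiyama–Kishi reaction: zerovalent nickel inserts into the alkenyl C–OTf bond, transmetalation gives the alkenylchromium species, which adds to the aldehyde and closes the 14-membered oxacycle at high dilution; the chromium-bound chiral sulfonamide ligand selects the aldehyde face and should set C7 as R, the remote selenide stereocenter having no say.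

**Step 9**
Reactants: 17 macrocyclic allylic alcohol; 18 tert-butyldimethylsilyl trifluoromethanesulfonate
Product: 19 2-(trimethylsilyl)ethyl (E)-2-[(5R,9E)-5-(tert-butyldimethylsilyloxy)-10,14,14-trimethyl-6-methylidene-13-(phenylselanyl)oxacyclotetradec-9-en-2-ylidene]acetate
Conditions: 18, 2,6-lutidine, CH2Cl2, −78 °C
Reagents that add atoms: 18 tert-butyldimethylsilyl trifluoromethanesulfonate, CC(C)(C)[Si](C)(C)OS(=O)(=O)C(F)(F)F
Why: Silylation of the secondary allylic alcohol; the bulky silyl ether also supplies the steric bias used in step 10.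

**Step 10**
Reactants: 19 macrocyclic selenide; 20 vinyl acetate
Product: 21 (1R,3R,4R,7R,11E)-3-acetoxy-7-(tert-butyldimethylsilyloxy)-4,15-epoxycembra-8(19),11-diene carrying CH2CO2CH2CH2SiMe3 on C4 in place of the methyl group
Conditions: Bu3SnH (1.5 equiv, syringe pump over 12 h), 2,2'-azobis(2-methylpropionitrile) (0.2 equiv), vinyl acetate/benzene (1:1), 75 °C, 19 at 5 mM
Reagents that add atoms: 20 vinyl acetate, C=COC(C)=O
Why: Proposed new method: Bu3Sn• abstracts the phenylselanyl group and the planar secondary C1 radical adds to the unsubstituted terminus of vinyl acetate (C1–C2); the resulting nucleophilic α-acetoxy radical at C3 attacks the β-carbon C4 of the β-alkoxyacrylate (C3–C4) and the α-ester radical takes hydrogen from Bu3SnH. The closest known reaction types are the Giese addition of alkyl radicals to vinyl esters and the 6-exo radical cyclization onto β-alkoxyacrylates used for oxane rings (tin hydride or SmI2 ketyl variants); their union as a transannular annulation is without direct precedent. The oxane ring closes in the 6-exo-trig mode and, because C1 and C4 are ring members of the macrocyclic ether, the same bond turns the 14-membered oxacycle into the 14-membered carbocycle. C1 is set in the intermolecular addition, which should occur on the ring face anti to the C7 silyloxy group (in the target the C2–C3 bridge and the C7 oxygen lie on opposite faces of the oxacycle); C4 then follows from the bridged topology (only the cis-bridged oxane with H on C1 and CH2CO2R on C4 pointing outward can form), and C3 from exo placement of the acetoxy group, away from the ten-carbon bridge and anti to C5. The step needs addition to vinyl acetate to beat reduction and β-fragmentation of the C1 radical, and ring closure to beat uptake of a second vinyl acetate; the large excess of vinyl acetate, the low stationary Bu3SnH concentration, the polarity match of radical and acceptor and the gem-dimethyl group on C15 should secure this.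

**Step 11**
Reactants: 21 bicyclic silyl ether ester
Product: 22 (1R,3R,4R,7R,11E)-3-acetoxy-7-hydroxy-4,15-epoxycembra-8(19),11-diene carrying CH2CO2H on C4 in place of the methyl group
Conditions: tris(dimethylamino)sulfonium difluorotrimethylsilicate (3 equiv), DMF, 0 → 25 °C; then aq. NH4Cl
Reagents that add atoms: none
Why: Fluoride attacks silicon: the 2-(trimethylsilyl)ethyl ester fragments to carboxylate, ethylene and Me3SiF and the silyl ether is cleaved, while the neutral anhydrous fluoride source should leave the acetate untouched.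

**Step 12**
Reactants: 22 hydroxy acid; 23 1-hydroxypyridine-2(1H)-thione
Product: 25 CNP0202897.1 (target), via thiohydroxamate ester 24 (not isolated)
Conditions: 23, N,N'-dicyclohexylcarbodiimide, 4-(dimethylamino)pyridine (cat.), CH2Cl2, 0 → 25 °C, dark; then t-BuSH (10 equiv), hν (tungsten lamp), 15 °C
Reagents that add atoms: none
Why: Barton reductive decarboxylation: the thiohydroxamate ester fragments under light to CO2 and the primary radical on the C4 side chain, and hydrogen transfer from the thiol should give the C4 methyl group without touching a stereocenter.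

**Compound list**

1 | geranylacetone, (E)-6,10-dimethylundeca-5,9-dien-2-one | CC(=O)CC/C=C(\C)CCC=C(C)C | starting material
2 | N-phenylbis(trifluoromethanesulfonimide) | O=S(=O)(N(c1ccccc1)S(=O)(=O)C(F)(F)F)C(F)(F)F | starting material
3 | (E)-6,10-dimethylundeca-1,5,9-trien-2-yl trifluoromethanesulfonate | C=C(OS(=O)(=O)C(F)(F)F)CC/C=C(\C)CCC=C(C)C | intermediate
4 | N-bromosuccinimide | O=C1CCC(=O)N1Br | starting material
5 | water | O | starting material
6 | (E)-9-bromo-10-hydroxy-6,10-dimethylundeca-1,5-dien-2-yl trifluoromethanesulfonate (racemic) | C=C(OS(=O)(=O)C(F)(F)F)CC/C=C(\C)CCC(Br)C(C)(C)O | intermediate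
7 | diphenyl diselenide | c1ccc(cc1)[Se][Se]c1ccccc1 | starting material
8 | (E)-8-(3,3-dimethyloxiran-2-yl)-6-methylocta-1,5-dien-2-yl trifluoromethanesulfonate (racemic, not isolated) | C=C(OS(=O)(=O)C(F)(F)F)CC/C=C(\C)CCC1OC1(C)C | intermediate
9 | (E)-10-hydroxy-6,10-dimethyl-9-(phenylselanyl)undeca-1,5-dien-2-yl trifluoromethanesulfonate (racemic) | C=C(OS(=O)(=O)C(F)(F)F)CC/C=C(\C)CCC([Se]c1ccccc1)C(C)(C)O | intermediate
10 | 3-bromo-1,1-dimethoxypropane | COC(CCBr)OC | starting material
11 | lithium acetylide–ethylenediamine complex | [Li+].[C-]#C.NCCN | starting material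
12 | 5,5-dimethoxypent-1-yne | C#CCCC(OC)OC | intermediate
13 | 2-(trimethylsilyl)ethyl chloroformate | C[Si](C)(C)CCOC(=O)Cl | starting material
14 | 2-(trimethylsilyl)ethyl 6,6-dimethoxyhex-2-ynoate | COC(CCC#CC(=O)OCC[Si](C)(C)C)OC | intermediate
15 | 2-(trimethylsilyl)ethyl (E)-3-{[(E)-2,6-dimethyl-3-(phenylselanyl)-10-(trifluoromethanesulfonyloxy)undeca-6,10-dien-2-yl]oxy}-6,6-dimethoxyhex-2-enoate (epimer mixture at the selenium-bearing carbon) | C=C(OS(=O)(=O)C(F)(F)F)CC/C=C(\C)CCC([Se]c1ccccc1)C(C)(C)O/C(CCC(OC)OC)=C/C(=O)OCC[Si](C)(C)C | intermediate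
16 | 2-(trimethylsilyl)ethyl (E)-3-{[(E)-2,6-dimethyl-3-(phenylselanyl)-10-(trifluoromethanesulfonyloxy)undeca-6,10-dien-2-yl]oxy}-6-oxohex-2-enoate (epimer mixture at the selenium-bearing carbon) | C=C(OS(=O)(=O)C(F)(F)F)CC/C=C(\C)CCC([Se]c1ccccc1)C(C)(C)O/C(CCC=O)=C/C(=O)OCC[Si](C)(C)C | intermediate
17 | 2-(trimethylsilyl)ethyl (E)-2-[(5R,9E)-5-hydroxy-10,14,14-trimethyl-6-methylidene-13-(phenylselanyl)oxacyclotetradec-9-en-2-ylidene]acetate (epimer mixture at C13 of the oxacycle) | C=C1CC/C=C(\C)CCC([Se]c2ccccc2)C(C)(C)O/C(=C/C(=O)OCC[Si](C)(C)C)CC[C@H]1O | intermediate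
18 | tert-butyldimethylsilyl trifluoromethanesulfonate | CC(C)(C)[Si](C)(C)OS(=O)(=O)C(F)(F)F | starting material
19 | 2-(trimethylsilyl)ethyl (E)-2-[(5R,9E)-5-(tert-butyldimethylsilyloxy)-10,14,14-trimethyl-6-methylidene-13-(phenylselanyl)oxacyclotetradec-9-en-2-ylidene]acetate (epimer mixture at C13 of the oxacycle) | C=C1CC/C=C(\C)CCC([Se]c2ccccc2)C(C)(C)O/C(=C/C(=O)OCC[Si](C)(C)C)CC[C@H]1O[Si](C)(C)C(C)(C)C | intermediate
20 | vinyl acetate | C=COC(C)=O | starting material
21 | (1R,3R,4R,7R,11E)-3-acetoxy-7-(tert-butyldimethylsilyloxy)-4,15-epoxycembra-8(19),11-diene with CH2CO2CH2CH2SiMe3 on C4 in place of methyl | C=C1CC/C=C(\C)CC[C@@H]2C[C@@H](OC(C)=O)[C@](CC(=O)OCC[Si](C)(C)C)(CC[C@H]1O[Si](C)(C)C(C)(C)C)OC2(C)C | intermediate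
22 | (1R,3R,4R,7R,11E)-3-acetoxy-7-hydroxy-4,15-epoxycembra-8(19),11-diene with CH2CO2H on C4 in place of methyl | C=C1CC/C=C(\C)CC[C@@H]2C[C@@H](OC(C)=O)[C@](CC(=O)O)(CC[C@H]1O)OC2(C)C | intermediate
23 | 1-hydroxypyridine-2(1H)-thione | ON1C=CC=CC1=S | starting material
24 | 2-thioxopyridin-1(2H)-yl ester of acid 22 (not isolated) | C=C1CC/C=C(\C)CC[C@@H]2C[C@@H](OC(C)=O)[C@](CC(=O)ON3C=CC=CC3=S)(CC[C@H]1O)OC2(C)C | intermediate
25 | CNP0202897.1, (1R,3R,4S,7R,11E)-3-acetoxy-4,15-epoxycembra-8(19),11-dien-7-ol | C=C1CC/C=C(\C)CC[C@@H]2C[C@@H](OC(C)=O)[C@](C)(CC[C@H]1O)OC2(C)C | target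

**Count and risks**

Total step count: 12. Longest linear sequence: 10 steps (steps 1, 2, 3, 6, 7, 8, 9, 10, 11, 12).

Steps most likely to fail:

1. Step 10 (proposed new method). The C1 radical may be reduced, or may lose the enol ether oxygen by β-fragmentation, before it meets vinyl acetate. The adduct radical may take up a second vinyl acetate before it closes the ring. The first C–C bond may form with poor facial selectivity with respect to C7. Fallback with known reactions, setting out from 19 and returning at 21: Giese addition of the C1 radical (Bu3SnH, 2,2'-azobis(2-methylpropionitrile), benzene, 80 °C) to vinylboronic acid pinacol ester, a far faster radical trap than vinyl acetate, should give the alkylboronic ester F1. Oxidation with NaBO3·4H2O should give the primary alcohol F2, and Dess–Martin oxidation the aldehyde F3 (F1 to F3 as C1 epimers). SmI2 with MeOH in THF at 0 °C then closes the C3–C4 bond by the established ketyl cyclization onto the β-alkoxyacrylate, again transannular, to give the hydroxy ester F4, whose C1 epimers are separated. The C3 hydroxyl is expected exo on the same grounds as in step 10, to be confirmed. Acetylation (Ac2O, 4-(dimethylamino)pyridine, pyridine) leads to 21.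

2. Step 6. The hindered tertiary alkoxide may add sluggishly, the ynoate may isomerise under base to the allenoate and dienoate, and the enol triflate may be lost under base. Fallback, setting out from 14 (with 9) and returning at 15: hydration of 14 (pyrrolidine, then aqueous acetic acid) should give the β-keto ester F5, and PPh3/CCl4 the β-chloro enoate F6. Addition–elimination of the potassium alkoxide of 9 (KN(SiMe3)2, THF, −78 °C) on F6 then gives 15 by substitution at a vinylogous acid chloride in place of addition to an alkyne.

3. Step 8. The ligand may not select the aldehyde face well enough in the ring-closing event, and intermolecular coupling may compete. Fallback, setting out from 16 and returning at 17: ligand-free ring closure (CrCl2, NiCl2 cat., DMSO/THF, high dilution) should give the C7-epimeric alcohols F7. Oxidation with MnO2, which spares the selenide, gives the macrocyclic enone F8. Corey–Bakshi–Shibata reduction with catecholborane and (S)-1-methyl-3,3-diphenyltetrahydro-1H,3H-pyrrolo[1,2-c][1,3,2]oxazaborole, with the alkenyl group acting as the large substituent, should return 17 as the R carbinol.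

**Further compounds**

F1 | step 10 | C1-(2-borylethyl) macrocycle: compound 19 with CH2CH2B(pin) in place of the phenylselanyl group (C1 epimers) | C=C1CC/C=C(\C)CCC(CCB2OC(C)(C)C(C)(C)O2)C(C)(C)O/C(=C/C(=O)OCC[Si](C)(C)C)CC[C@H]1O[Si](C)(C)C(C)(C)C
F2 | step 10 | C1-(2-hydroxyethyl) macrocycle (C1 epimers) | C=C1CC/C=C(\C)CCC(CCO)C(C)(C)O/C(=C/C(=O)OCC[Si](C)(C)C)CC[C@H]1O[Si](C)(C)C(C)(C)C
F3 | step 10 | C1-(2-oxoethyl) macrocycle (C1 epimers) | C=C1CC/C=C(\C)CCC(CC=O)C(C)(C)O/C(=C/C(=O)OCC[Si](C)(C)C)CC[C@H]1O[Si](C)(C)C(C)(C)C
F4 | step 10 | C3 alcohol corresponding to 21 (hydroxyl in place of acetoxy) | C=C1CC/C=C(\C)CC[C@@H]2C[C@@H](O)[C@](CC(=O)OCC[Si](C)(C)C)(CC[C@H]1O[Si](C)(C)C(C)(C)C)OC2(C)C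
F5 | step 6 | 2-(trimethylsilyl)ethyl 6,6-dimethoxy-3-oxohexanoate | COC(CCC(=O)CC(=O)OCC[Si](C)(C)C)OC
F6 | step 6 | 2-(trimethylsilyl)ethyl (Z)-3-chloro-6,6-dimethoxyhex-2-enoate | COC(CC/C(Cl)=C/C(=O)OCC[Si](C)(C)C)OC
F7 | step 8 | C5-epimeric mixture of macrocyclic alcohol 17 (oxacycle numbering) | C=C1CC/C=C(\C)CCC([Se]c2ccccc2)C(C)(C)O/C(=C/C(=O)OCC[Si](C)(C)C)CCC1O
F8 | step 8 | macrocyclic enone, 5-oxo analogue of 17 (oxacycle numbering) | C=C1CC/C=C(\C)CCC([Se]c2ccccc2)C(C)(C)O/C(=C/C(=O)OCC[Si](C)(C)C)CCC1=O
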